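The earlier runs and the new flask are simulated with constants of no real substance; noise was put on by code.

Treat the free starting material as a first-order decay, and ask for its time constant.

| setting | beta | epsilon | flask |
|---|---|---|---|
| starting material | 21 mM | 32 mM | 42 mM |
| solid reagent | 1.2 equiv | 1.2 equiv | 1.20 equiv |
| remark | run made earlier | run made earlier |  |
| time |  |  | 50 min |

| run | time / min | product / % | starting material / % |
|---|---|---|---|
| beta | 1.50 | 0 | 99.8 |
| beta | 5.00 | 3.0 | 95.6 |
| beta | 8.00 | 5.8 | 90.1 |
| beta | 12.0 | 11.8 | 82.0 |
| beta | 20.0 | 24.7 | 68.0 |
| beta | 25.0 | 32.8 | 59.2 |
| beta | 30.0 | 40.2 | 52.7 |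
| epsilon | 4.00 | 2.6 | 97.0 |
| epsilon | 8.00 | 5.9 | 89.9 |
| epsilon | 12.0 | 11.7 | 82.6 |
| epsilon | 15.0 | 15.5 | 76.6 |
| epsilon | 20.0 | 23.3 | 67.2 |
| epsilon | 25.0 | 30.1 | 60.0 |
| epsilon | 30.0 | 37.3 | 53.3 |

(readings scatter by 0.3 percentage points)

- solid, in amounts per volume of the solution: solid reagent
- the numbers in the tables scatter with a standard deviation of 0.3 percentage points
- at the start none of the solid reagent is in solution
- a reading of starting material is of its free form alone

- red: doubling the solubility of the solid reagent, all else as stated
- violet: doubling the dissolution coefficient of the solid reagent, all else as stated

1. how much product there is at 50 min, in percent of the starting material charged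
2. the change that raises the amount of product at 50 min, in percent of the starting material charged most ("none" if none brings more than 2 percentage points) (red / violet / none)
3. amount of product at 50 min, in percent of the starting material charged, after red

The flask holds 1.20 equiv of solid reagent, so starting material is the limiting reagent and I take product as the end state. The question is how fast it is approached. Between 12.0 min and 30.0 min, beta gives τ = 40.7 min, the time in which free starting material falls by a factor of e.

First setting, the charge. Epsilon gives 41.1 min, so by hand I carry τ to 42 mM. The part read as neither species at 30.0 min is 9.40% in epsilon, and I keep that.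

Second setting, time. Beta extrapolated back to the full charge gives a lag L = 3.92 min. So at 50 min I expect 32.2% starting material and 58.4% product.

Third, solubility. If dissolved reagent sits near saturation, red takes τ to 20.4 min, which leaves 10.4% starting material and 80.2% product, a gain of 22 percentage points.

Fourth, the dissolution coefficient. If violet takes L to 1.96 min, it gains 1.5 points. By hand, red gains more than violet.

The forecast says 56%, red, and 82% after red, on the ground: “Doubling solubility doubles the rate”. My product is higher than its figure, and my red figure is lower.

The flask gives 57.2%. Red is best, with 16 points against 11 points for violet, and reaches 73.6%.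

    starting material + partner ⇌ product + released group (K = 1.00, k = 1.60 M⁻¹ min⁻¹)
    released group → by-product carried off (k = 0.540 min⁻¹)
    solid reagent ⇌ partner, rate k3*(cs3 - [partner]) while solid is left; crystals form when [partner] > cs3 (solubility = 28.0 mM, k = 0.0560 min⁻¹)
    starting material + released group ⇌ idle adduct, settled at all times (K = 190 M⁻¹)

At 25.0 min the partner, the solid reagent in solution, stands at 50.4% of saturation. Free starting material in the flask reads 36.2% at 50.0 min against my 32.2%. With the same L, that makes τ 45.3 min instead of 40.7 min. The neighbouring flask with 71 mM of starting material keeps 41% unbound at 50.0 min, so with the same L its τ is 51.7 min.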